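**Plan**

- The butane chain is numbered C1 (CH2 on the guaiacyl ring, ring A) to C4 (CH2 on the syringyl ring, ring B); the target is (2S,3R). The retrosynthesis first removes two O-benzyl groups, then cuts C2–CH3 and C1–ring A together.
- This double cut is possible because C2 carries a methyl group and a CH2–ring A arm beside the C3 stereocentre. That is the pattern left when a terminal C1=C2 alkene takes methyl at C2 and a metal at C1, and C1 is then arylated.
- The remaining (R)-alkene is cut at C3–CH3 (SN2′ methylation of an (E)-allylic bromide) and at C2=C3 (cross-metathesis of the ring B allylarene with butenediol).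
- Forward: ring B allyl ether, then the C1–C4 chain by metathesis, bromide, C3 methyl, C2 methyl plus ring A in one pot, debenzylation. The chain is built linearly and no ring is formed.
- Stereochemistry: C3 (R) comes from the chiral copper–ferrocenyl diphosphine catalyst in the SN2′ step; C2 (S) comes from the chiral zirconocene in the carboalumination, by catalyst control beside the C3 centre.

Key step: step 6

Assumption: the absolute sense of induction of the two chiral catalysts is taken from their behaviour with simple substrates ((R,R)-diphosphine in the SN2′ methylation of (E)-allylic bromides, (−)-zirconocene in the methylalumination of 1-alkenes); if a first run shows the opposite sense, the antipodal catalyst is used.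

**Route**

Step 1
Reactants: 1 4-allyl-2,6-dimethoxyphenol
Product: 2 5-allyl-2-(benzyloxy)-1,3-dimethoxybenzene
Conditions: BnBr, K2CO3, DMF, 60 °C
Reagents that add atoms: benzyl bromide, BrCc1ccccc1
Why: Williamson ether synthesis, in which the phenoxide formed with K2CO3 should displace bromide from the benzylic halide cleanly even between two ortho methoxy groups, while the allyl group is untouched.

Step 2
Reactants: 2 5-allyl-2-(benzyloxy)-1,3-dimethoxybenzene
Product: 3 (E)-4-[4-(benzyloxy)-3,5-dimethoxyphenyl]but-2-en-1-ol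
Conditions: (Z)-but-2-ene-1,4-diol (4 equiv), second-generation Grubbs catalyst RuCl2(=CHPh)(H2IMes)(PCy3) (3 mol%), 1,4-benzoquinone (10 mol%), CH2Cl2, 40 °C
Reagents that add atoms: (Z)-but-2-ene-1,4-diol, OC/C=C\CO
Why: Olefin cross-metathesis of a terminal allylarene with an excess of a symmetrical allylic diol should give the (E)-allylic alcohol as the favoured isomer, with benzoquinone suppressing ruthenium hydride alkene migration and the alcohol stage allowing any (Z)-isomer to be removed before the stereodefining step.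

Step 3
Reactants: 3 (E)-4-[4-(benzyloxy)-3,5-dimethoxyphenyl]but-2-en-1-ol
Product: 4 2-(benzyloxy)-5-[(E)-4-bromobut-2-en-1-yl]-1,3-dimethoxybenzene
Conditions: CBr4, PPh3, CH2Cl2, 0 °C
Reagents that add atoms: carbon tetrabromide, BrC(Br)(Br)Br
Why: Appel reaction, in which SN2 displacement of the primary alkoxyphosphonium by bromide should give the allylic bromide without allylic transposition or loss of E-geometry, the aryl ethers being inert.

Step 4
Reactants: 4 2-(benzyloxy)-5-[(E)-4-bromobut-2-en-1-yl]-1,3-dimethoxybenzene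
Product: 5 (R)-2-(benzyloxy)-1,3-dimethoxy-5-(2-methylbut-3-en-1-yl)benzene
Conditions: MeMgBr (1.2 equiv), CuBr·SMe2 (2 mol%), (R,R)-Taniaphos = (Rp)-1-[(R)-α-(dimethylamino)-2-(diphenylphosphino)benzyl]-2-(diphenylphosphino)ferrocene (2.4 mol%), CH2Cl2, −75 °C
Reagents that add atoms: methylmagnesium bromide, C[Mg]Br
Why: Copper-catalysed asymmetric allylic alkylation with a Grignard reagent, in which the chiral monovalent copper–diphosphine methyl complex should attack the alkene carbon remote from bromide (SN2′) and eliminate reductively from the trivalent σ-allyl copper before it equilibrates, so that methyl arrives at C3 on the face chosen by the ligand and sets the (R) centre beside a new terminal C1=C2 alkene.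

Step 5
Reactants: 6 4-bromo-2-methoxyphenol
Product: 7 1-(benzyloxy)-4-bromo-2-methoxybenzene
Conditions: BnBr, K2CO3, DMF, 23 °C
Reagents that add atoms: benzyl bromide, BrCc1ccccc1
Why: Williamson ether synthesis on an unhindered phenol, the aryl bromide being unreactive under these conditions.

Step 6
Reactants: 5 (R)-2-(benzyloxy)-1,3-dimethoxy-5-(2-methylbut-3-en-1-yl)benzene; 7 1-(benzyloxy)-4-bromo-2-methoxybenzene; 8 trimethylaluminium
Product: 11 (2S,3R)-1-[4-(benzyloxy)-3-methoxyphenyl]-4-[4-(benzyloxy)-3,5-dimethoxyphenyl]-2,3-dimethylbutane, via alkyldimethylalane 9 (not isolated), via alkylzinc triflate 10 (not isolated)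
Conditions: 8 (3 equiv), (−)-bis(1-neomenthylindenyl)zirconium dichloride [(−)-(NMI)2ZrCl2] (5 mol%), CH2Cl2, 0 to 23 °C; volatiles removed in vacuo; Zn(OTf)2, DMF, 70 °C; then 7 (2 equiv), PdCl2(DPEphos) (3 mol%), i-Bu2AlH (6 mol%), DMF/THF, 23 to 60 °C
Reagents that add atoms: trimethylaluminium (compound 8, supplies the C2 methyl group), C[Al](C)C
Why: Me3Al and the zirconocene dichloride generate a cationic chiral methylzirconocene that inserts the C1=C2 alkene of 5 with methyl going to the internal carbon C2 and the metal to C1, and zirconium-to-aluminium exchange releases the primary alane 9 (zirconium-catalysed asymmetric carboalumination, the ZACA reaction). After excess Me3Al is pumped off, Zn(OTf)2 in DMF turns 9 into the alkylzinc 10, and zerovalent palladium (from divalent PdCl2(DPEphos) and i-Bu2AlH) undergoes oxidative addition into 7, transmetalation and reductive elimination, which the wide bite angle of DPEphos favours over β-hydride elimination (Negishi coupling); the closest known reaction type is the one-pot carboalumination–palladium cross-coupling of terminal alkenes with organic halides. No ring is closed; two skeletal bonds (C2–CH3 and C1–ring A) and one stereocentre are formed. The C2 configuration is set by the zirconocene: the (−)-enantiomer, known to turn simple 1-alkenes into the alanes of (R)-2-methylalkan-1-ols, should add methyl to the same face here and give (2R)-9, which is called (2S) in 11 only because the CIP priorities change when the metal is replaced by aryl. The step needs regioselectivity, secured by the single monosubstituted alkene, and face selectivity at C2 beside the C3 centre, which rests on catalyst control because the meso-type relationship fixes the catalyst–substrate pairing; the (2R,3R) diastereomer of 11 expected from incomplete control would be removed by chromatography or crystallisation. Only aryl ether oxygens are present, which excess Me3Al tolerates, and the excess of 7 absorbs any methyl transfer from residual methylaluminium species.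

Step 7
Reactants: 11 (2S,3R)-1-[4-(benzyloxy)-3-methoxyphenyl]-4-[4-(benzyloxy)-3,5-dimethoxyphenyl]-2,3-dimethylbutane
Product: 12 4-[(2R,3S)-4-(4-hydroxy-3-methoxyphenyl)-2,3-dimethylbutyl]-2,6-dimethoxyphenol (CID53359576)
Conditions: H2 (1 atm), 10% Pd/C, EtOAc/MeOH, 23 °C
Reagents that add atoms: none
Why: Heterogeneous catalytic hydrogenolysis should cleave both benzylic C–O bonds to give the free phenols, while the methoxy groups, the saturated chain and its two non-benzylic stereocentres are not affected.

**Compound list**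

1 | 4-allyl-2,6-dimethoxyphenol | C=CCc1cc(OC)c(O)c(OC)c1 | starting material
2 | 5-allyl-2-(benzyloxy)-1,3-dimethoxybenzene | C=CCc1cc(OC)c(OCc2ccccc2)c(OC)c1 | intermediate
3 | (E)-4-[4-(benzyloxy)-3,5-dimethoxyphenyl]but-2-en-1-ol | OC/C=C/Cc1cc(OC)c(OCc2ccccc2)c(OC)c1 | intermediate
4 | 2-(benzyloxy)-5-[(E)-4-bromobut-2-en-1-yl]-1,3-dimethoxybenzene | BrC/C=C/Cc1cc(OC)c(OCc2ccccc2)c(OC)c1 | intermediate
5 | (R)-2-(benzyloxy)-1,3-dimethoxy-5-(2-methylbut-3-en-1-yl)benzene | C=C[C@H](C)Cc1cc(OC)c(OCc2ccccc2)c(OC)c1 | intermediate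
6 | 4-bromo-2-methoxyphenol | COc1cc(Br)ccc1O | starting material
7 | 1-(benzyloxy)-4-bromo-2-methoxybenzene | COc1cc(Br)ccc1OCc1ccccc1 | intermediate
8 | trimethylaluminium | C[Al](C)C | starting material
9 | dimethyl[(2R,3R)-4-[4-(benzyloxy)-3,5-dimethoxyphenyl]-2,3-dimethylbutyl]alane | C[Al](C)C[C@H](C)[C@H](C)Cc1cc(OC)c(OCc2ccccc2)c(OC)c1 | intermediate (not isolated)
10 | [(2R,3R)-4-[4-(benzyloxy)-3,5-dimethoxyphenyl]-2,3-dimethylbutyl]zinc triflate | O=S(=O)(O[Zn]C[C@H](C)[C@H](C)Cc1cc(OC)c(OCc2ccccc2)c(OC)c1)C(F)(F)F | intermediate (not isolated)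
11 | (2S,3R)-1-[4-(benzyloxy)-3-methoxyphenyl]-4-[4-(benzyloxy)-3,5-dimethoxyphenyl]-2,3-dimethylbutane | COc1cc(C[C@H](C)[C@H](C)Cc2cc(OC)c(OCc3ccccc3)c(OC)c2)ccc1OCc1ccccc1 | intermediate
12 | 4-[(2R,3S)-4-(4-hydroxy-3-methoxyphenyl)-2,3-dimethylbutyl]-2,6-dimethoxyphenol | COc1cc(C[C@H](C)[C@H](C)Cc2cc(OC)c(O)c(OC)c2)ccc1O | target

Total steps: 7. Longest linear sequence: 6 steps (steps 1, 2, 3, 4, 6 and 7); step 5 is the one-step side branch to 7.

**Steps most likely to fail**

Step 6. The methylzirconation may show incomplete face selectivity, because catalyst control must operate beside, and possibly against, the allylic C3 centre. Insertion into the branched alkene may also be slow, and methyl transfer from dimethylaluminium residues may compete in the palladium coupling. The fallback sets out from 5 and returns at 11, with the C2 centre set by an oxazolidinone auxiliary instead of the zirconocene. Hydroboration–oxidation of 5 (9-BBN, THF; NaOH, H2O2) gives (R)-4-[4-(benzyloxy)-3,5-dimethoxyphenyl]-3-methylbutan-1-ol F1. Oxidation (TEMPO, PhI(OAc)2, MeCN/H2O) gives (R)-4-[4-(benzyloxy)-3,5-dimethoxyphenyl]-3-methylbutanoic acid F2. Activation with PivCl and Et3N in THF at −20 °C gives (R)-4-[4-(benzyloxy)-3,5-dimethoxyphenyl]-3-methylbutanoic pivalic anhydride F3 (not isolated). This acylates lithiated (R)-4-benzyloxazolidin-2-one (n-BuLi, THF, −78 °C) to give (R)-4-benzyl-3-[(R)-4-[4-(benzyloxy)-3,5-dimethoxyphenyl]-3-methylbutanoyl]oxazolidin-2-one F4. Evans alkylation (NaN(SiMe3)2, THF, −78 °C; MeI) places methyl on the enolate face away from the benzyl group and should give (R)-4-benzyl-3-[(2R,3R)-4-[4-(benzyloxy)-3,5-dimethoxyphenyl]-2,3-dimethylbutanoyl]oxazolidin-2-one F5, the minor diastereomer being separable at this stage. LiBH4 (THF, MeOH, 0 °C) releases (2R,3R)-4-[4-(benzyloxy)-3,5-dimethoxyphenyl]-2,3-dimethylbutan-1-ol F6. I2, PPh3 and imidazole (CH2Cl2, 23 °C) give (2R,3R)-4-[4-(benzyloxy)-3,5-dimethoxyphenyl]-1-iodo-2,3-dimethylbutane F7. Zinc insertion (Zn dust, LiCl, THF, 40 °C) gives [(2R,3R)-4-[4-(benzyloxy)-3,5-dimethoxyphenyl]-2,3-dimethylbutyl]zinc iodide F8 (not isolated), and Negishi coupling with 7 (Pd(OAc)2, SPhos, THF, 50 °C) returns to 11.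

Step 4. Uncatalysed Grignard substitution or a residual (Z)-bromide may erode the branched (SN2′) selectivity or the enantioselectivity, and the absolute sense of the ligand is assumed, not secured. The fallback sets out from 3 and returns at 5, with C3 set by a reagent whose facial rule is established. Sharpless asymmetric epoxidation of 3 (Ti(OiPr)4, L-(+)-diethyl tartrate, t-BuOOH, 4 Å molecular sieves, CH2Cl2, −20 °C) should give [(2S,3S)-3-[4-(benzyloxy)-3,5-dimethoxybenzyl]oxiran-2-yl]methanol F9. Me3Al (CH2Cl2/hexane, 0 °C) opens the epoxide at C3 with inversion and should give (2R,3R)-4-[4-(benzyloxy)-3,5-dimethoxyphenyl]-3-methylbutane-1,2-diol F10. Deoxygenation of the 1,2-diol to the terminal alkene (PPh3, I2, imidazole, toluene, 110 °C; Garegg–Samuelsson olefination) returns to 5.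

Step 2. Cross-metathesis with an unactivated allylic diol may give incomplete E-selectivity and homodimer of the allylarene, and an E/Z mixture would lower the selectivity of step 4. The fallback sets out from 2 and returns at 3, building the chain at the ester oxidation level with an electron-poor partner that couples selectively and with high E-preference. Cross-metathesis of 2 with methyl acrylate (second-generation Grubbs catalyst RuCl2(=CHPh)(H2IMes)(PCy3), CH2Cl2, 40 °C) gives methyl (E)-4-[4-(benzyloxy)-3,5-dimethoxyphenyl]but-2-enoate F11. Reduction with i-Bu2AlH (CH2Cl2, −78 °C) returns to 3.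

**Further compounds**

F1 | step 6 | (R)-4-[4-(benzyloxy)-3,5-dimethoxyphenyl]-3-methylbutan-1-ol | OCC[C@H](C)Cc1cc(OC)c(OCc2ccccc2)c(OC)c1
F2 | step 6 | (R)-4-[4-(benzyloxy)-3,5-dimethoxyphenyl]-3-methylbutanoic acid | OC(=O)C[C@H](C)Cc1cc(OC)c(OCc2ccccc2)c(OC)c1
F3 | step 6 | (R)-4-[4-(benzyloxy)-3,5-dimethoxyphenyl]-3-methylbutanoic pivalic anhydride | CC(C)(C)C(=O)OC(=O)C[C@H](C)Cc1cc(OC)c(OCc2ccccc2)c(OC)c1
F4 | step 6 | (R)-4-benzyl-3-[(R)-4-[4-(benzyloxy)-3,5-dimethoxyphenyl]-3-methylbutanoyl]oxazolidin-2-one | O=C(C[C@H](C)Cc1cc(OC)c(OCc2ccccc2)c(OC)c1)N1[C@H](Cc2ccccc2)COC1=O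
F5 | step 6 | (R)-4-benzyl-3-[(2R,3R)-4-[4-(benzyloxy)-3,5-dimethoxyphenyl]-2,3-dimethylbutanoyl]oxazolidin-2-one | O=C([C@H](C)[C@H](C)Cc1cc(OC)c(OCc2ccccc2)c(OC)c1)N1[C@H](Cc2ccccc2)COC1=O
F6 | step 6 | (2R,3R)-4-[4-(benzyloxy)-3,5-dimethoxyphenyl]-2,3-dimethylbutan-1-ol | OC[C@H](C)[C@H](C)Cc1cc(OC)c(OCc2ccccc2)c(OC)c1
F7 | step 6 | (2R,3R)-4-[4-(benzyloxy)-3,5-dimethoxyphenyl]-1-iodo-2,3-dimethylbutane | IC[C@H](C)[C@H](C)Cc1cc(OC)c(OCc2ccccc2)c(OC)c1
F8 | step 6 | [(2R,3R)-4-[4-(benzyloxy)-3,5-dimethoxyphenyl]-2,3-dimethylbutyl]zinc iodide | I[Zn]C[C@H](C)[C@H](C)Cc1cc(OC)c(OCc2ccccc2)c(OC)c1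
F9 | step 4 | [(2S,3S)-3-[4-(benzyloxy)-3,5-dimethoxybenzyl]oxiran-2-yl]methanol | OC[C@@H]1O[C@H]1Cc1cc(OC)c(OCc2ccccc2)c(OC)c1
F10 | step 4 | (2R,3R)-4-[4-(benzyloxy)-3,5-dimethoxyphenyl]-3-methylbutane-1,2-diol | OC[C@H](O)[C@H](C)Cc1cc(OC)c(OCc2ccccc2)c(OC)c1
F11 | step 2 | methyl (E)-4-[4-(benzyloxy)-3,5-dimethoxyphenyl]but-2-enoate | COC(=O)/C=C/Cc1cc(OC)c(OCc2ccccc2)c(OC)c1
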